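**Plan**

- Retrosynthesis: the O5–Si bond is cut last; then O1–C2 and C4–C4a of the pyranone ring are cut together, giving phenol 7 and (E)-4-methoxycinnamoyl chloride 9; the C8–prenyl bond is cut back to 5-methoxyresorcinol.
- Enabling feature: the A ring is a phloroglucinol. C4a lies between C5–O and C8a–O1 and para to the C7 methoxy, so it is an enol-like carbon nucleophile ortho to the O1 phenol (a 1,3-C,O-dinucleophile). C2–C3–C4 is a cinnamoyl 1,3-dielectrophile, and the C8 prenyl blocks the other ortho carbon.
- Forward: the A-ring substituents are set first (O5 silyl ether, MOM-directed lithiation and prenylation at C8). The pyranone ring then closes in one pot by Mg-templated C-acylation at C4a followed by oxa-Michael addition of O1 to C2.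
- Stereochemistry: the only stereocentre, C2 (S), is set by a bifunctional cinchona thiourea in the oxa-Michael stage and is kept by a buffered, non-basic desilylation.

Key step: step 6

The thiourea pseudoenantiomer is chosen to direct the phenoxide to the Si face of C-β (giving 2S).

**Step 1**
Reactants: 1 5-methoxybenzene-1,3-diol (5-methoxyresorcinol)
Product: 2 3-methoxy-5-(triisopropylsilyloxy)phenol
Conditions: NaH (1.0 equiv), THF, 0 °C; TIPSCl (1.0 equiv), 0 °C→rt
Reagents that add atoms: chlorotriisopropylsilane, CC(C)[Si](Cl)(C(C)C)C(C)C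
Why: O-silylation of the monosodium phenoxide of a symmetric diol should give the mono-ether statistically (diol and bis-ether are separable and recyclable); the bulky TIPS ether later shields its neighbouring ring positions and masks O5.

**Step 2**
Reactants: 2 3-methoxy-5-(triisopropylsilyloxy)phenol
Product: 3 1-methoxy-3-(methoxymethoxy)-5-(triisopropylsilyloxy)benzene
Conditions: NaH, THF, 0 °C; MOMCl, 0 °C→rt
Reagents that add atoms: chloromethyl methyl ether, COCCl
Why: Williamson-type MOM protection of the phenoxide installs the directing group for ortho-lithiation.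

**Step 3**
Reactants: 3 1-methoxy-3-(methoxymethoxy)-5-(triisopropylsilyloxy)benzene; 4 1-bromo-3-methylbut-2-ene (prenyl bromide)
Product: 6 1-methoxy-3-(methoxymethoxy)-2-(3-methylbut-2-en-1-yl)-5-(triisopropylsilyloxy)benzene, via aryllithium 5 (not isolated)
Conditions: n-BuLi, THF, 0 °C; CuBr·SMe2 (10 mol%), 4, −78 °C→rt
Reagents that add atoms: none
Why: Directed ortho-metalation should occur at the carbon between OMOM and OMe (cooperative coordination, while the positions next to OTIPS are shielded), and Cu-catalysed SN2 allylation of the aryllithium places the prenyl group there.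

**Step 4**
Reactants: 6 1-methoxy-3-(methoxymethoxy)-2-(3-methylbut-2-en-1-yl)-5-(triisopropylsilyloxy)benzene
Product: 7 3-methoxy-2-(3-methylbut-2-en-1-yl)-5-(triisopropylsilyloxy)phenol
Conditions: conc. HCl (cat.), MeOH, rt
Reagents that add atoms: none
Why: Acid-catalysed transacetalisation should cleave the MOM acetal at room temperature while the aryl TIPS ether and the trisubstituted alkene stay intact.

**Step 5**
Reactants: 8 (E)-4-methoxycinnamic acid
Product: 9 (E)-4-methoxycinnamoyl chloride
Conditions: (COCl)2, DMF (cat.), CH2Cl2, 0 °C→rt; used crude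
Reagents that add atoms: oxalyl chloride, ClC(=O)C(=O)Cl
Why: Vilsmeier-type activation converts the acid into the acid chloride with the E geometry retained.

**Step 6**
Reactants: 7 3-methoxy-2-(3-methylbut-2-en-1-yl)-5-(triisopropylsilyloxy)phenol; 9 (E)-4-methoxycinnamoyl chloride
Product: 12 (2S)-7-methoxy-2-(4-methoxyphenyl)-8-(3-methylbut-2-en-1-yl)-5-(triisopropylsilyloxy)-2,3-dihydro-4H-chromen-4-one, via bromomagnesium phenoxide 10 (not isolated), via chalcone 11 (not isolated)
Conditions: EtMgBr (1.0 equiv), Et2O, 0 °C; solvent switch to toluene; 9, 0 °C→rt; aq. NH4Cl wash, dry (no isolation); quinidine- or quinine-derived 9-epi-thiourea 1-[3,5-bis(trifluoromethyl)phenyl]-3-(6′-methoxycinchonan-9-yl)thiourea (10 mol%, pseudoenantiomer that gives the 2S flavanone), toluene, 0 °C→rt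
Reagents that add atoms: none
Why: EtMgBr turns 7 into the aryloxymagnesium bromide 10, whose Mg binds the acyl chloride carbonyl and delivers the acyl carbon through a six-membered transition state to the only free ortho carbon (C4a), giving chalcone 11 after proton transfer; the thiourea then H-bonds the enone carbonyl while its quinuclidine deprotonates the 2′-OH, and the phenoxide adds to C-β. The closest known reaction types are the chelation-controlled ortho-acylation of magnesium phenoxides with acyl chlorides (template Friedel–Crafts acylation) and the organocatalytic asymmetric cyclisation of 2′-hydroxychalcones to flavanones. The pyranone ring closes by a 6-endo-trig oxa-Michael addition. C2 is set by the catalyst, which should hold the ion-paired phenoxide over the Si face of C-β and so give the 2S configuration. The step needs C- over O-acylation and C4a over C6, which the Mg template in a non-coordinating solvent and the prenyl group on the other ortho carbon should secure; only O1 can cyclise because O5 is silylated, which excludes the 6-prenyl regioisomer. The 6′-silyloxy group also shifts the chalcone–flavanone equilibrium toward the ring, which should limit loss of ee by retro-oxa-Michael opening.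

**Step 7**
Reactants: 12 (2S)-7-methoxy-2-(4-methoxyphenyl)-8-(3-methylbut-2-en-1-yl)-5-(triisopropylsilyloxy)-2,3-dihydro-4H-chromen-4-one
Product: 13 Flowerine, (2S)-5-hydroxy-7-methoxy-2-(4-methoxyphenyl)-8-(3-methylbut-2-en-1-yl)-2,3-dihydro-4H-chromen-4-one
Conditions: TBAF (1.2 equiv), AcOH (1.2 equiv), THF, 0 °C
Reagents that add atoms: none
Why: Fluoride-mediated cleavage of the aryl silyl ether, buffered with acetic acid, keeps the medium non-basic so that the flavanone should not open by E1cB and C2 is retained.

**Compound list**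

1 | 5-methoxybenzene-1,3-diol | COc1cc(O)cc(O)c1 | starting material
2 | 3-methoxy-5-(triisopropylsilyloxy)phenol | COc1cc(O)cc(O[Si](C(C)C)(C(C)C)C(C)C)c1 | intermediate
3 | 1-methoxy-3-(methoxymethoxy)-5-(triisopropylsilyloxy)benzene | COCOc1cc(OC)cc(O[Si](C(C)C)(C(C)C)C(C)C)c1 | intermediate
4 | 1-bromo-3-methylbut-2-ene (prenyl bromide) | CC(C)=CCBr | starting material
5 | [2-methoxy-6-(methoxymethoxy)-4-(triisopropylsilyloxy)phenyl]lithium | [Li]c1c(OC)cc(O[Si](C(C)C)(C(C)C)C(C)C)cc1OCOC | intermediate
6 | 1-methoxy-3-(methoxymethoxy)-2-(3-methylbut-2-en-1-yl)-5-(triisopropylsilyloxy)benzene | COCOc1cc(O[Si](C(C)C)(C(C)C)C(C)C)cc(OC)c1CC=C(C)C | intermediate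
7 | 3-methoxy-2-(3-methylbut-2-en-1-yl)-5-(triisopropylsilyloxy)phenol | Oc1cc(O[Si](C(C)C)(C(C)C)C(C)C)cc(OC)c1CC=C(C)C | intermediate
8 | (E)-4-methoxycinnamic acid | COc1ccc(/C=C/C(=O)O)cc1 | starting material
9 | (E)-4-methoxycinnamoyl chloride | COc1ccc(/C=C/C(=O)Cl)cc1 | intermediate
10 | bromomagnesium 3-methoxy-2-(3-methylbut-2-en-1-yl)-5-(triisopropylsilyloxy)phenoxide | Br[Mg]Oc1cc(O[Si](C(C)C)(C(C)C)C(C)C)cc(OC)c1CC=C(C)C | intermediate
11 | (E)-1-[2-hydroxy-4-methoxy-3-(3-methylbut-2-en-1-yl)-6-(triisopropylsilyloxy)phenyl]-3-(4-methoxyphenyl)prop-2-en-1-one | COc1ccc(/C=C/C(=O)c2c(O)c(CC=C(C)C)c(OC)cc2O[Si](C(C)C)(C(C)C)C(C)C)cc1 | intermediate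
12 | (2S)-7-methoxy-2-(4-methoxyphenyl)-8-(3-methylbut-2-en-1-yl)-5-(triisopropylsilyloxy)-2,3-dihydro-4H-chromen-4-one | COc1ccc([C@@H]2CC(=O)c3c(O[Si](C(C)C)(C(C)C)C(C)C)cc(OC)c(CC=C(C)C)c3O2)cc1 | intermediate
13 | Flowerine, (2S)-5-hydroxy-7-methoxy-2-(4-methoxyphenyl)-8-(3-methylbut-2-en-1-yl)-2,3-dihydro-4H-chromen-4-one | COc1ccc([C@@H]2CC(=O)c3c(O)cc(OC)c(CC=C(C)C)c3O2)cc1 | target

**Step count**

Total steps: 7. Longest linear sequence: 6 (steps 1, 2, 3, 4, 6 and 7 from 5-methoxyresorcinol).

**Steps most likely to fail**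

Step 6. The ring closure may proceed with poor facial selectivity, or the flavanone may lose ee by reversible retro-oxa-Michael opening under the amine catalyst; O-acylation of the magnesium phenoxide may also compete with C-acylation. The fallback sets out from 7 and sets the stereocentre by C2–aryl bond formation instead. The magnesium phenoxide of 7 is C-acetylated with acetyl chloride to 1-[2-hydroxy-4-methoxy-3-(3-methylbut-2-en-1-yl)-6-(triisopropylsilyloxy)phenyl]ethanone F1. Condensation with DMF dimethyl acetal gives the enaminone (E)-3-(dimethylamino)-1-[2-hydroxy-4-methoxy-3-(3-methylbut-2-en-1-yl)-6-(triisopropylsilyloxy)phenyl]prop-2-en-1-one F2. Dilute HCl in CH2Cl2 closes it to the chromone 7-methoxy-8-(3-methylbut-2-en-1-yl)-5-(triisopropylsilyloxy)-4H-chromen-4-one F3. A Pd(II)/t-BuPyOx-catalysed asymmetric conjugate addition of 4-methoxyphenylboronic acid (ligand antipode chosen for 2S) then comes back to the route at 12.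

Step 3. Lithiation may take place at a ring carbon other than the one between OMOM and OMe, or the aryl-metal may capture prenyl bromide in the SN2′ sense and give the 1,1-dimethylallyl isomer. The fallback sets out from 2 and moves the prenyl group from oxygen to carbon by a sigmatropic shift. Phenol 2 is O-alkylated with 3-chloro-3-methylbut-1-yne (DBU, CuCl2 cat., MeCN) to triisopropyl[3-methoxy-5-(2-methylbut-3-yn-2-yloxy)phenoxy]silane F4. Lindlar semi-hydrogenation gives the 1,1-dimethylallyl ether triisopropyl[3-methoxy-5-(2-methylbut-3-en-2-yloxy)phenoxy]silane F5. Thermal aromatic Claisen rearrangement (toluene, 120 °C), directed to the less hindered ortho carbon next to OMe, comes back to the route at 7, so steps 2 to 4 are bypassed.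

Step 4. Under acid the freed phenol may add to the prenyl double bond (chroman formation), or the silyl ether may be lost during acetal cleavage. The fallback sets out from 2 and uses a directing group that is removed without acid. Phenol 2 is carbamoylated (ClCONEt2, NaH) to 3-methoxy-5-(triisopropylsilyloxy)phenyl N,N-diethylcarbamate F6. Ortho-lithiation (s-BuLi, TMEDA, THF, −78 °C), CuBr·SMe2 and prenyl bromide give 3-methoxy-2-(3-methylbut-2-en-1-yl)-5-(triisopropylsilyloxy)phenyl N,N-diethylcarbamate F7. Reductive cleavage with LiAlH4 (THF, 0 °C) comes back to the route at 7.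

**Further compounds**

F1 | step 6 | 1-[2-hydroxy-4-methoxy-3-(3-methylbut-2-en-1-yl)-6-(triisopropylsilyloxy)phenyl]ethanone | CC(=O)c1c(O)c(CC=C(C)C)c(OC)cc1O[Si](C(C)C)(C(C)C)C(C)C
F2 | step 6 | (E)-3-(dimethylamino)-1-[2-hydroxy-4-methoxy-3-(3-methylbut-2-en-1-yl)-6-(triisopropylsilyloxy)phenyl]prop-2-en-1-one | CN(C)/C=C/C(=O)c1c(O)c(CC=C(C)C)c(OC)cc1O[Si](C(C)C)(C(C)C)C(C)C
F3 | step 6 | 7-methoxy-8-(3-methylbut-2-en-1-yl)-5-(triisopropylsilyloxy)-4H-chromen-4-one | COc1cc(O[Si](C(C)C)(C(C)C)C(C)C)c2c(=O)ccoc2c1CC=C(C)C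
F4 | step 3 | triisopropyl[3-methoxy-5-(2-methylbut-3-yn-2-yloxy)phenoxy]silane | C#CC(C)(C)Oc1cc(OC)cc(O[Si](C(C)C)(C(C)C)C(C)C)c1
F5 | step 3 | triisopropyl[3-methoxy-5-(2-methylbut-3-en-2-yloxy)phenoxy]silane | C=CC(C)(C)Oc1cc(OC)cc(O[Si](C(C)C)(C(C)C)C(C)C)c1
F6 | step 4 | 3-methoxy-5-(triisopropylsilyloxy)phenyl N,N-diethylcarbamate | CCN(CC)C(=O)Oc1cc(OC)cc(O[Si](C(C)C)(C(C)C)C(C)C)c1
F7 | step 4 | 3-methoxy-2-(3-methylbut-2-en-1-yl)-5-(triisopropylsilyloxy)phenyl N,N-diethylcarbamate | CCN(CC)C(=O)Oc1cc(O[Si](C(C)C)(C(C)C)C(C)C)cc(OC)c1CC=C(C)C
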